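**Retrosynthetic overview**
1. Target 15 ⇒ cut C4′–C5′ (side chain labelled C1′–C17′ outward from the ring). The pieces are the trans-fused bicyclic oxepine enol ether 7 (a masked hydroxy-aldehyde whose O–CH= carbon is lithiated and used as an acyl-anion equivalent) and a homofarnesyl organometallic from sulfide 10. A 1,2-metallate shift on copper makes the C–C bond, the E-trisubstituted alkene and the free tertiary OH in one operation.
2. 7 ⇒ hydroxy ketone 3 by one-carbon Wittig homologation and acetal/enol-ether ring closure; 10 ⇒ (E,E)-farnesyl bromide 8 + thioanisole 9.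
3. 3 ⇒ (E)-geranylacetone 1 by enantioselective cation–olefin cyclization, which sets both stereocentres.
4. Ring order: cyclohexane first (step 1); temporary seven-membered oxacycle second (step 3); the oxacycle is opened again in the key step 5.

Assumption: recombinant squalene–hopene cyclase is treated as an accessible biocatalyst, not a starting material; geranylacetone is used as the ≥96 % E isomer and farnesyl bromide as the E,E isomer.

**Route**

Step 1
Reactants: 1 (5E)-6,10-dimethylundeca-5,9-dien-2-one [(E)-geranylacetone]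
Product: 3 4-[(1S,2S)-2-hydroxy-2,6,6-trimethylcyclohexyl]butan-2-one, via bicyclic enol ether 2 (not isolated)
Conditions: squalene–hopene cyclase from Alicyclobacillus acidocaldarius (recombinant, E. coli whole cells), citrate buffer pH 6.0, 2-hydroxypropyl-β-cyclodextrin, 30 °C, 72 h; extract; 1 M HCl, THF, 23 °C
Reagents that add atoms: water, O
Why: Enzyme-controlled proton-initiated cation–olefin (polyene) cyclization through a chair fold, terminated by the ketone oxygen, adds C and O anti across the E-alkene and so sets both ring stereocentres (both S, OH trans to the side chain) in the sense of the natural hopene/ambrox series, after which dilute acid only hydrolyses the cyclic enol ether 2 to 3.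

Step 2
Reactants: 3 4-[(1S,2S)-2-hydroxy-2,6,6-trimethylcyclohexyl]butan-2-one; 4 (methoxymethyl)triphenylphosphonium chloride
Product: 5 (1S,2S)-2-(4-methoxy-3-methylbut-3-en-1-yl)-1,3,3-trimethylcyclohexan-1-ol (E/Z mixture)
Conditions: 4 (3 equiv), KOtBu (3 equiv), THF, 0 °C; then 3, 0 → 23 °C
Reagents that add atoms: 4 (methoxymethyl)triphenylphosphonium chloride, COC[P+](c1ccccc1)(c1ccccc1)c1ccccc1.[Cl-]
Why: Wittig methoxymethylenation of a methyl ketone (one-carbon homologation, with excess ylide covering the free tertiary alkoxide) creates no stereocentre, and the E/Z mixture does not matter because both isomers give the same oxocarbenium ion in step 3.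

Step 3
Reactants: 5 (1S,2S)-2-(4-methoxy-3-methylbut-3-en-1-yl)-1,3,3-trimethylcyclohexan-1-ol
Product: 7 (5aS,9aS)-3,6,6,9a-tetramethyl-4,5,5a,6,7,8,9,9a-octahydro-1-benzoxepine, via cyclic methyl acetal 6 (not isolated)
Conditions: PPTS (0.1 equiv), CH2Cl2 (0.01 M), 23 °C; then PPTS (0.3 equiv), pyridine (0.5 equiv), PhCl, 135 °C, MeOH distilled off
Reagents that add atoms: none
Why: Acid-catalysed intramolecular hydroalkoxylation of the enol ether (oxocarbenium ion captured by the tethered tertiary alcohol to give a trans-fused seven-membered mixed acetal) followed by thermal acetal-to-enol-ether elimination of methanol can only deprotonate at the methyl-bearing carbon, so the endocyclic trisubstituted enol ether forms and the ring stereocentres are untouched.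

Step 4
Reactants: 8 (2E,6E)-1-bromo-3,7,11-trimethyldodeca-2,6,10-triene [(E,E)-farnesyl bromide]; 9 thioanisole
Product: 10 phenyl (3E,7E)-4,8,12-trimethyltrideca-3,7,11-trien-1-yl sulfide (homofarnesyl phenyl sulfide)
Conditions: 9, n-BuLi, DABCO, THF, 0 °C; then 8, −78 → 0 °C
Reagents that add atoms: 9 thioanisole, CSc1ccccc1
Why: Corey–Seebach-type homologation in which (phenylthio)methyllithium displaces the primary allylic bromide by SN2 at the unhindered CH2 terminus, adding C5′ without moving or isomerising the E-alkenes.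

Step 5
Reactants: 7 (5aS,9aS)-3,6,6,9a-tetramethyl-4,5,5a,6,7,8,9,9a-octahydro-1-benzoxepine; 10 phenyl (3E,7E)-4,8,12-trimethyltrideca-3,7,11-trien-1-yl sulfide
Product: 15 (1S,2S)-1,3,3-trimethyl-2-[(3E,7E,11E)-3,8,12,16-tetramethylheptadeca-3,7,11,15-tetraen-1-yl]cyclohexan-1-ol (target), via homofarnesyllithium 11 (not isolated), via lithiated oxepine 12 (not isolated), via lithium cuprate 13 (not isolated), via alkenylcopper alkoxide 14 (not isolated)
Conditions: 10 (1.5 equiv), lithium 4,4'-di-tert-butylbiphenylide (3.1 equiv), THF, −78 °C; CuBr·SMe2 (1.5 equiv), Me2S, −78 → −40 °C; add 12 [from 7 (1.0 equiv), t-BuLi (1.2 equiv), THF–pentane, −78 → 0 °C]; −40 → 23 °C, 12 h; aq NH4Cl/NH3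
Reagents that add atoms: none
Why: Proposed new method: reductive lithiation of sulfide 10 gives the primary alkyllithium 11 and t-BuLi removes the vinylic O–CH= proton of 7 to give 12, an α-alkoxyalkenyllithium that is an acyl-anion equivalent of the masked aldehyde carbon C4′; on copper the two carbanionic carbons (C4′ and C5′, otherwise electrophilic as aldehyde and halide carbons) are joined by a 1,2-metallate shift in which the homofarnesyl group migrates from Cu to C4′ in the alkene plane anti to the departing ring oxygen (inversion at C4′), so the new chain ends up trans and the copper (then H, by protonation with retention) cis to the ring-side CH2, which fixes the 3′E alkene and frees the tertiary alkoxide in the same event; the closest known reaction is the Kocienski cuprate 1,2-metallate rearrangement of 5-lithio-2,3-dihydrofurans and 6-lithio-3,4-dihydro-2H-pyrans to E-trisubstituted alkenols (the homogeraniol/homofarnesol chemistry), extended here to a seven-membered, β-methylated ring with a tertiary alkoxide leaving group, and no stereocentre is formed or touched.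

**Compound list**
1 | (5E)-6,10-dimethylundeca-5,9-dien-2-one [(E)-geranylacetone] | CC(=O)CC/C=C(\C)CCC=C(C)C | starting material
2 | (4aS,8aS)-2,5,5,8a-tetramethyl-4a,5,6,7,8,8a-hexahydro-4H-chromene (trans-fused bicyclic enol ether) | CC1=CC[C@H]2C(C)(C)CCC[C@]2(C)O1 | intermediate (not isolated)
3 | 4-[(1S,2S)-2-hydroxy-2,6,6-trimethylcyclohexyl]butan-2-one | CC(=O)CC[C@H]1C(C)(C)CCC[C@]1(C)O | intermediate
4 | (methoxymethyl)triphenylphosphonium chloride | COC[P+](c1ccccc1)(c1ccccc1)c1ccccc1.[Cl-] | starting material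
5 | (1S,2S)-2-(4-methoxy-3-methylbut-3-en-1-yl)-1,3,3-trimethylcyclohexan-1-ol (E/Z mixture) | COC=C(C)CC[C@H]1C(C)(C)CCC[C@]1(C)O | intermediate
6 | (5aS,9aS)-2-methoxy-3,6,6,9a-tetramethyldecahydro-1-benzoxepine (epimers at C2 and C3) | COC1C(C)CC[C@H]2C(C)(C)CCC[C@]2(C)O1 | intermediate (not isolated)
7 | (5aS,9aS)-3,6,6,9a-tetramethyl-4,5,5a,6,7,8,9,9a-octahydro-1-benzoxepine (trans-fused, O–CH=C(CH3) enol ether) | C1=C(C)CC[C@H]2C(C)(C)CCC[C@]2(C)O1 | intermediate
8 | (2E,6E)-1-bromo-3,7,11-trimethyldodeca-2,6,10-triene [(E,E)-farnesyl bromide] | CC(C)=CCC/C(C)=C/CC/C(C)=C/CBr | starting material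
9 | thioanisole (methyl phenyl sulfide) | CSc1ccccc1 | starting material
10 | phenyl (3E,7E)-4,8,12-trimethyltrideca-3,7,11-trien-1-yl sulfide | CC(C)=CCC/C(C)=C/CC/C(C)=C/CCSc1ccccc1 | intermediate
11 | [(3E,7E)-4,8,12-trimethyltrideca-3,7,11-trien-1-yl]lithium (homofarnesyllithium) | CC(C)=CCC/C(C)=C/CC/C(C)=C/CC[Li] | intermediate (not isolated)
12 | [(5aS,9aS)-3,6,6,9a-tetramethyl-4,5,5a,6,7,8,9,9a-octahydro-1-benzoxepin-2-yl]lithium | [Li]C1=C(C)CC[C@H]2C(C)(C)CCC[C@]2(C)O1 | intermediate (not isolated)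
13 | lithium [(3E,7E)-4,8,12-trimethyltrideca-3,7,11-trien-1-yl][(5aS,9aS)-3,6,6,9a-tetramethyl-4,5,5a,6,7,8,9,9a-octahydro-1-benzoxepin-2-yl]cuprate | [Li+].CC(C)=CCC/C(C)=C/CC/C(C)=C/CC[Cu-]C1=C(C)CC[C@H]2C(C)(C)CCC[C@]2(C)O1 | intermediate (not isolated)
14 | lithium (1S,2S)-2-[(3Z,7E,11E)-4-cuprio-3,8,12,16-tetramethylheptadeca-3,7,11,15-tetraen-1-yl]-1,3,3-trimethylcyclohexan-1-olate (Cu cis to C2′, homofarnesyl chain trans to C2′) | [Li+].CC(C)=CCC/C(C)=C/CC/C(C)=C/CC/C([Cu])=C(\C)CC[C@H]1C(C)(C)CCC[C@]1(C)[O-] | intermediate (not isolated)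
15 | (1S,2S)-1,3,3-trimethyl-2-[(3E,7E,11E)-3,8,12,16-tetramethylheptadeca-3,7,11,15-tetraen-1-yl]cyclohexan-1-ol (CNP0273209.1) | CC(C)=CCC/C(C)=C/CC/C(C)=C/CC/C=C(\C)CC[C@H]1C(C)(C)CCC[C@]1(C)O | target

**Step count and risks**
Total steps: 5. Longest linear sequence: 4 (1 → 3 → 5 → 7 → 15).

Step 5 is the most likely to fail: the metallate shift is untested on a seven-membered ring with a tertiary alkoxide leaving group, and allylic lithiation of 7 may compete. The fallback drops the carbenoid logic and builds the C5′–C6′ bond by sulfone alkylation; it sets out from 3 (and uses 8) and comes back at 15. Ketone 3 is olefinated with triethyl phosphonoacetate/NaH in THF (about 4:1 E/Z expected, E isomer separated) to ethyl (2E)-5-[(1S,2S)-2-hydroxy-2,6,6-trimethylcyclohexyl]-3-methylpent-2-enoate F1. Reduction with i-Bu2AlH gives (1S,2S)-2-[(3E)-5-hydroxy-3-methylpent-3-en-1-yl]-1,3,3-trimethylcyclohexan-1-ol F2, and MsCl/Et3N then LiBr gives (1S,2S)-2-[(3E)-5-bromo-3-methylpent-3-en-1-yl]-1,3,3-trimethylcyclohexan-1-ol F3. Separately, 8 and PhSO2Na in DMF give [(2E,6E)-3,7,11-trimethyldodeca-2,6,10-trien-1-yl]sulfonylbenzene F4. Its lithio anion (n-BuLi, THF, −78 °C, 2.2 equiv to cover the free OH) alkylates F3 to (1S,2S)-2-[(3E,7E,11E)-6-(benzenesulfonyl)-3,8,12,16-tetramethylheptadeca-3,7,11,15-tetraen-1-yl]-1,3,3-trimethylcyclohexan-1-ol F5. Reductive desulfonylation with PdCl2(dppp)/LiBHEt3 in THF at 0 °C gives 15.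

Step 1 is the second risk: enzyme activity on the short C13 substrate may be low. The fallback replaces biocatalysis by a reagent-controlled chemical cyclization of the derived acid; it sets out from 1 and comes back at 3. Haloform degradation of 1 (NaOBr, dioxane/water, 0 °C) gives (4E)-5,9-dimethyldeca-4,8-dienoic acid F6. Proton-initiated cyclization with the SnCl4 complex of (R)-2-hydroxy-2'-(2-fluorobenzyloxy)-1,1'-binaphthyl (toluene, −78 °C; the ligand antipode is used if the sense proves opposite) gives (4aS,8aS)-5,5,8a-trimethyloctahydro-2H-chromen-2-one F7, which is upgraded by recrystallisation. MeLi (1.05 equiv, THF, −78 °C) then opens the lactone to 3.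

Step 3 is the third risk: closure of the seven-membered ring by a hindered tertiary alcohol may lose to oligomeric acetals. The fallback replaces the acid-driven acetal elimination by a base-driven elimination from an isolated lactol; it sets out from 5 and comes back at 7. Mild hydrolysis of 5 (oxalic acid, wet THF) gives 4-[(1S,2S)-2-hydroxy-2,6,6-trimethylcyclohexyl]-2-methylbutanal F8, which equilibrates with its lactol (5aS,9aS)-3,6,6,9a-tetramethyldecahydro-1-benzoxepin-2-ol F9. MsCl/Et3N in CH2Cl2 (−60 → 23 °C) converts F9 into (5aS,9aS)-3,6,6,9a-tetramethyldecahydro-1-benzoxepin-2-yl methanesulfonate F10, which eliminates in the flask to 7.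

**Further compounds**
F1 | step 5 | ethyl (2E)-5-[(1S,2S)-2-hydroxy-2,6,6-trimethylcyclohexyl]-3-methylpent-2-enoate | CCOC(=O)/C=C(\C)CC[C@H]1C(C)(C)CCC[C@]1(C)O
F2 | step 5 | (1S,2S)-2-[(3E)-5-hydroxy-3-methylpent-3-en-1-yl]-1,3,3-trimethylcyclohexan-1-ol | OC/C=C(\C)CC[C@H]1C(C)(C)CCC[C@]1(C)O
F3 | step 5 | (1S,2S)-2-[(3E)-5-bromo-3-methylpent-3-en-1-yl]-1,3,3-trimethylcyclohexan-1-ol | BrC/C=C(\C)CC[C@H]1C(C)(C)CCC[C@]1(C)O
F4 | step 5 | [(2E,6E)-3,7,11-trimethyldodeca-2,6,10-trien-1-yl]sulfonylbenzene | CC(C)=CCC/C(C)=C/CC/C(C)=C/CS(=O)(=O)c1ccccc1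
F5 | step 5 | (1S,2S)-2-[(3E,7E,11E)-6-(benzenesulfonyl)-3,8,12,16-tetramethylheptadeca-3,7,11,15-tetraen-1-yl]-1,3,3-trimethylcyclohexan-1-ol (epimers at the sulfonyl carbon) | CC(C)=CCC/C(C)=C/CC/C(C)=C/C(C/C=C(\C)CC[C@H]1C(C)(C)CCC[C@]1(C)O)S(=O)(=O)c1ccccc1
F6 | step 1 | (4E)-5,9-dimethyldeca-4,8-dienoic acid | CC(C)=CCC/C(C)=C/CCC(=O)O
F7 | step 1 | (4aS,8aS)-5,5,8a-trimethyloctahydro-2H-chromen-2-one | O=C1CC[C@H]2C(C)(C)CCC[C@]2(C)O1
F8 | step 3 | 4-[(1S,2S)-2-hydroxy-2,6,6-trimethylcyclohexyl]-2-methylbutanal (epimers at C2) | O=CC(C)CC[C@H]1C(C)(C)CCC[C@]1(C)O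
F9 | step 3 | (5aS,9aS)-3,6,6,9a-tetramethyldecahydro-1-benzoxepin-2-ol (epimers at C2 and C3) | OC1C(C)CC[C@H]2C(C)(C)CCC[C@]2(C)O1
F10 | step 3 | (5aS,9aS)-3,6,6,9a-tetramethyldecahydro-1-benzoxepin-2-yl methanesulfonate (epimers at C2 and C3) | CS(=O)(=O)OC1C(C)CC[C@H]2C(C)(C)CCC[C@]2(C)O1
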